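The 20-membered bis-lactam ring is opened at the bond between the secondary amine nitrogen and the adjacent CH2 of the four-carbon chain. The key step closes this N–CH2 bond by a Fukuyama–Mitsunobu macrocyclisation: a 2-nitrobenzenesulfonamide on the three-carbon arm is alkylated by the primary alcohol ending the four-carbon arm. It exploits the acidity that the sulfonyl group lends this one nitrogen and the turn imposed by the two Z-enamides on the cis-fused hexahydrodibenzofuranone. The precursor is an open bis-(Z)-enamide; its core comes from an enantioselective Diels–Alder reaction followed by an intramolecular oxa-Michael addition.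

Key step: step 12

Assumption: one enantiomer of the diol catalyst of step 4 is taken to give the (1S)-aldehyde 6 by analogy with 2-alkyl acroleins; which one is to be established on the first run.

Step 1
Reactants: 1 1-(5-bromo-2-hydroxyphenyl)ethan-1-one
Product: 2 1-[5-bromo-2-(methoxymethoxy)phenyl]ethan-1-one
Conditions: NaH, DMF, 0 °C; MOMCl, 0 °C → rt
Reagents that add atoms: chloromethyl methyl ether, COCCl
Why: Williamson-type O-alkylation of the sodium phenoxide gives an acetal ether that survives base, ylide and oxidant and falls off in the acid step 7.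

Step 2
Reactants: 2 1-[5-bromo-2-(methoxymethoxy)phenyl]ethan-1-one
Product: 3 4-bromo-1-(methoxymethoxy)-2-(prop-1-en-2-yl)benzene
Conditions: Ph3PCH3Br, KOt-Bu, THF, 0 °C → rt
Reagents that add atoms: methyltriphenylphosphonium bromide, C[P+](c1ccccc1)(c1ccccc1)c1ccccc1.[Br-]
Why: Wittig methylenation of the aryl methyl ketone with the non-stabilised ylide should give the 1,1-disubstituted alkene.

Step 3
Reactants: 3 4-bromo-1-(methoxymethoxy)-2-(prop-1-en-2-yl)benzene
Product: 4 2-[5-bromo-2-(methoxymethoxy)phenyl]prop-2-enal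
Conditions: SeO2, 1,4-dioxane/H2O, 80 °C
Reagents that add atoms: selenium dioxide, O=[Se]=O
Why: Riley allylic oxidation (ene reaction, then 2,3-sigmatropic shift) of the only allylic CH3 should give the 2-aryl acrolein, which is used at once.

Step 4
Reactants: 4 2-[5-bromo-2-(methoxymethoxy)phenyl]prop-2-enal; 5 (E)-3-[(tert-butyldimethylsilyl)oxy]-N,N-dimethylbuta-1,3-dien-1-amine
Product: 6 (1S,2S)-1-[5-bromo-2-(methoxymethoxy)phenyl]-4-[(tert-butyldimethylsilyl)oxy]-2-(dimethylamino)cyclohex-3-ene-1-carbaldehyde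
Conditions: trans-α,α,α',α'-tetra(1-naphthyl)-2,2-dimethyl-1,3-dioxolane-4,5-dimethanol (20 mol %; the enantiomer that gives the (1S)-aldehyde), toluene, −78 °C
Reagents that add atoms: none
Why: Hydrogen-bond-catalysed Diels–Alder reaction of a 1-amino-3-siloxydiene with a 2-substituted acrolein: the diene CH2 terminus bonds to the acrolein β-carbon, the chiral diol binds the formyl group and blocks one face of the dienophile so that the quaternary C1 is set by the catalyst, and the endo approach places NMe2 cis to CHO at C2 (a centre removed in step 7).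

Step 5
Reactants: 7 diphenyl phosphite; 8 tert-butyl bromoacetate
Product: 9 tert-butyl 2-(diphenoxyphosphoryl)acetate
Conditions: Et3N, CH2Cl2, 0 °C → rt
Reagents that add atoms: none
Why: Michaelis–Becker P-alkylation of the phosphite anion by the α-bromo ester gives the diaryl phosphonoacetate needed for Z-selective olefination.

Step 6
Reactants: 6 cycloadduct aldehyde; 9 tert-butyl 2-(diphenoxyphosphoryl)acetate
Product: 10 tert-butyl (2Z)-3-{(1S,2S)-1-[5-bromo-2-(methoxymethoxy)phenyl]-4-[(tert-butyldimethylsilyl)oxy]-2-(dimethylamino)cyclohex-3-en-1-yl}prop-2-enoate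
Conditions: 9, NaH, THF, 0 °C; then 6, −78 → 0 °C
Reagents that add atoms: none
Why: Z-selective Horner–Wadsworth–Emmons olefination: the electron-poor aryloxy groups make oxaphosphetane collapse faster than equilibration, so the kinetic cis adduct should give the Z-enoate, and the non-enolisable aldehyde cannot epimerise.

Step 7
Reactants: 10 Z-enoate
Product: 12 (2Z)-3-[(4aR,9bS)-8-bromo-3-oxo-1,2,3,4-tetrahydrodibenzo[b,d]furan-9b(4aH)-yl]prop-2-enoic acid, via phenolic enone acid 11 (not isolated)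
Conditions: TFA/CH2Cl2/H2O (10:10:1), 0 °C → rt; evaporate; sat. aq. NaHCO3/THF, rt; then pH 3
Reagents that add atoms: none
Why: Acid hydrolyses the silyl enol ether, eliminates dimethylamine to the enone and cleaves the MOM ether and tert-butyl ester; the phenol then adds to the only enone β-carbon in a 5-exo-trig oxa-Michael reaction that can only give the cis-fused ring, so C4a (R) is dictated by the quaternary centre.

Step 8
Reactants: 13 propane-1,3-diamine; 14 2-nitrobenzenesulfonyl chloride
Product: 15 N-(3-aminopropyl)-2-nitrobenzenesulfonamide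
Conditions: 13 (5 equiv), CH2Cl2, 0 °C, slow addition of 14
Reagents that add atoms: none
Why: Sulfonylation of an amine; the excess of diamine should hold the reaction at the mono-sulfonamide.

Step 9
Reactants: 12 tricyclic Z-acrylic acid; 15 N-(3-aminopropyl)-2-nitrobenzenesulfonamide
Product: 16 (2Z)-3-[(4aR,9bS)-8-bromo-3-oxo-1,2,3,4-tetrahydrodibenzo[b,d]furan-9b(4aH)-yl]-N-{3-[(2-nitrophenyl)sulfonylamino]propyl}prop-2-enamide
Conditions: EDC·HCl, HOBt, i-Pr2NEt, DMF, 0 °C → rt
Reagents that add atoms: none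
Why: Carbodiimide/HOBt amide coupling acylates the primary amine and not the sulfonamide N–H, and should leave the Z-alkene and both stereocentres untouched.

Step 10
Reactants: 17 (Z)-3-iodoprop-2-enoic acid; 18 4-aminobutan-1-ol
Product: 19 (2Z)-N-(4-hydroxybutyl)-3-iodoprop-2-enamide
Conditions: EDC·HCl, HOBt, i-Pr2NEt, CH2Cl2, 0 °C
Reagents that add atoms: none
Why: Amide coupling of the pre-activated acid is chemoselective for the amine over the alcohol, and the low temperature should prevent addition–elimination at the vinyl iodide.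

Step 11
Reactants: 16 bromo amide; 19 (2Z)-N-(4-hydroxybutyl)-3-iodoprop-2-enamide
Product: 21 (2Z)-3-[(4aR,9bS)-8-[(1Z)-3-[(4-hydroxybutyl)amino]-3-oxoprop-1-en-1-yl]-3-oxo-1,2,3,4-tetrahydrodibenzo[b,d]furan-9b(4aH)-yl]-N-{3-[(2-nitrophenyl)sulfonylamino]propyl}prop-2-enamide, via aryl pinacol boronate 20 (not isolated)
Conditions: B2pin2, Pd(dppf)Cl2 (5 mol %), KOAc, 1,4-dioxane, 85 °C; then 19, aq. K3PO4, 45 °C
Reagents that add atoms: bis(pinacolato)diboron, CC1(C)OB(OC1(C)C)B1OC(C)(C)C(C)(C)O1 (supplies the boryl group of 20 only)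
Why: One-pot Miyaura borylation/Suzuki–Miyaura coupling: the boronate couples with the Z-vinyl iodide, and oxidative addition and reductive elimination should keep the alkene geometry at this mild temperature.

Step 12
Reactants: 21 seco sulfonamide alcohol
Product: 22 the target macrocycle bearing a 2-nitrobenzenesulfonyl group on the ring amine nitrogen, (4aR,9bS), both enamides Z
Conditions: PPh3, DIAD, toluene/THF, 0.002 M, slow addition of 21, rt
Reagents that add atoms: none
Why: PPh3 and DIAD form the betaine, which deprotonates the sulfonamide N–H (pKa about 10) and turns the primary alcohol into an alkoxyphosphonium ion; the sulfonamide anion then displaces Ph3P=O at the primary carbon in an SN2 reaction and forms the N–CH2 bond. The closest known reaction is the Fukuyama–Mitsunobu alkylation of 2-nitrobenzenesulfonamides, which is used to close macrocyclic polyamine lactams. The 20-membered ring closes in the exo-tet mode, and no stereocentre is formed or touched. The step needs N-alkylation of the sulfonamide over the two amide N–H groups and over intermolecular coupling: only the sulfonamide is acidic enough for the betaine, the four-carbon spacer makes imidate or pyrrolidine formation from the neighbouring amide slow, and high dilution with slow addition should suppress oligomers. The two Z-enamides and the rigid cis-fused tricycle turn both arms to the same side, which brings N and CH2 close. The ketone, aryl ether and enamides are inert to these neutral redox conditions.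

Step 13
Reactants: 22 N-(2-nitrophenylsulfonyl) macrocycle
Product: 23 target macrocycle, (4aR,9bS), both enamides Z
Conditions: PhSH, K2CO3, MeCN, rt
Reagents that add atoms: none
Why: Fukuyama deprotection: the thiolate adds at the sulfonyl-bearing ring carbon of the nitroarene (Meisenheimer adduct), SO2 is lost and the secondary amine is freed, while the β-substituted secondary Z-acrylamides are poor thiol acceptors at room temperature.

Compound list
1 | 1-(5-bromo-2-hydroxyphenyl)ethan-1-one | CC(=O)c1cc(Br)ccc1O | starting material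
2 | 1-[5-bromo-2-(methoxymethoxy)phenyl]ethan-1-one | CC(=O)c1cc(Br)ccc1OCOC | intermediate
3 | 4-bromo-1-(methoxymethoxy)-2-(prop-1-en-2-yl)benzene | CC(=C)c1cc(Br)ccc1OCOC | intermediate
4 | 2-[5-bromo-2-(methoxymethoxy)phenyl]prop-2-enal | C=C(C=O)c1cc(Br)ccc1OCOC | intermediate
5 | (E)-3-[(tert-butyldimethylsilyl)oxy]-N,N-dimethylbuta-1,3-dien-1-amine | CN(C)/C=C/C(=C)O[Si](C)(C)C(C)(C)C | starting material
6 | (1S,2S)-1-[5-bromo-2-(methoxymethoxy)phenyl]-4-[(tert-butyldimethylsilyl)oxy]-2-(dimethylamino)cyclohex-3-ene-1-carbaldehyde | CC(C)(C)[Si](C)(C)OC=1CC[C@](C=O)(c2cc(Br)ccc2OCOC)[C@@H](N(C)C)C=1 | intermediate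
7 | diphenyl phosphite | O=[PH](Oc1ccccc1)Oc1ccccc1 | starting material
8 | tert-butyl bromoacetate | CC(C)(C)OC(=O)CBr | starting material
9 | tert-butyl 2-(diphenoxyphosphoryl)acetate | CC(C)(C)OC(=O)CP(=O)(Oc1ccccc1)Oc1ccccc1 | intermediate
10 | tert-butyl (2Z)-3-{(1S,2S)-1-[5-bromo-2-(methoxymethoxy)phenyl]-4-[(tert-butyldimethylsilyl)oxy]-2-(dimethylamino)cyclohex-3-en-1-yl}prop-2-enoate | CC(C)(C)[Si](C)(C)OC=1CC[C@](/C=C\C(=O)OC(C)(C)C)(c2cc(Br)ccc2OCOC)[C@@H](N(C)C)C=1 | intermediate
11 | (2Z)-3-[(1S)-1-(5-bromo-2-hydroxyphenyl)-4-oxocyclohex-2-en-1-yl]prop-2-enoic acid | O=C1CC[C@](/C=C\C(=O)O)(c2cc(Br)ccc2O)C=C1 | intermediate (not isolated)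
12 | (2Z)-3-[(4aR,9bS)-8-bromo-3-oxo-1,2,3,4-tetrahydrodibenzo[b,d]furan-9b(4aH)-yl]prop-2-enoic acid | O=C1CC[C@]2(/C=C\C(=O)O)c3cc(Br)ccc3O[C@@H]2C1 | intermediate
13 | propane-1,3-diamine | NCCCN | starting material
14 | 2-nitrobenzenesulfonyl chloride | O=S(=O)(Cl)c1ccccc1[N+](=O)[O-] | starting material
15 | N-(3-aminopropyl)-2-nitrobenzenesulfonamide | NCCCNS(=O)(=O)c1ccccc1[N+](=O)[O-] | intermediate
16 | (2Z)-3-[(4aR,9bS)-8-bromo-3-oxo-1,2,3,4-tetrahydrodibenzo[b,d]furan-9b(4aH)-yl]-N-{3-[(2-nitrophenyl)sulfonylamino]propyl}prop-2-enamide | O=C1CC[C@]2(/C=C\C(=O)NCCCNS(=O)(=O)c4ccccc4[N+](=O)[O-])c3cc(Br)ccc3O[C@@H]2C1 | intermediate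
17 | (Z)-3-iodoprop-2-enoic acid | OC(=O)/C=C\I | starting material
18 | 4-aminobutan-1-ol | NCCCCO | starting material
19 | (2Z)-N-(4-hydroxybutyl)-3-iodoprop-2-enamide | OCCCCNC(=O)/C=C\I | intermediate
20 | 8-(4,4,5,5-tetramethyl-1,3,2-dioxaborolan-2-yl) analogue of 16 | O=C1CC[C@]2(/C=C\C(=O)NCCCNS(=O)(=O)c4ccccc4[N+](=O)[O-])c3cc(B4OC(C)(C)C(C)(C)O4)ccc3O[C@@H]2C1 | intermediate (not isolated)
21 | (2Z)-3-[(4aR,9bS)-8-[(1Z)-3-[(4-hydroxybutyl)amino]-3-oxoprop-1-en-1-yl]-3-oxo-1,2,3,4-tetrahydrodibenzo[b,d]furan-9b(4aH)-yl]-N-{3-[(2-nitrophenyl)sulfonylamino]propyl}prop-2-enamide | O=C1CC[C@]2(/C=C\C(=O)NCCCNS(=O)(=O)c4ccccc4[N+](=O)[O-])c3cc(/C=C\C(=O)NCCCCO)ccc3O[C@@H]2C1 | intermediate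
22 | target macrocycle with a 2-nitrobenzenesulfonyl group on the ring amine nitrogen, (4aR,9bS), Z,Z | O=C1CC[C@]23/C=C\C(=O)NCCCN(S(=O)(=O)c5ccccc5[N+](=O)[O-])CCCCNC(=O)/C=C\c4ccc(c2c4)O[C@@H]3C1 | intermediate
23 | target: 20-membered bis-(Z)-enamide spermidine lactam on the (4aR,9bS)-3-oxo-hexahydrodibenzofuran core | O=C1CC[C@]23/C=C\C(=O)NCCCNCCCCNC(=O)/C=C\c4ccc(c2c4)O[C@@H]3C1 | target

Total step count: 13. Longest linear sequence: 10 steps (steps 1, 2, 3, 4, 6, 7, 9, 11, 12, 13).

Steps most likely to fail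

Step 4. The diol catalyst may discriminate the faces of the 2-aryl acrolein poorly, or hetero-Diels–Alder addition across the formyl group may compete. Fallback, setting out from 4 and 5: the cycloaddition is run without catalyst (toluene, 0 °C → rt) to give the racemic endo cycloadduct F1. Olefination with 9 as in step 6 gives the racemic Z-enoate F2. The enantiomers are then separated by preparative chromatography on a chiral stationary phase, which sets aside the (1R,2R) enantiomer F3 and returns to the route at 10.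

Step 12. Intermolecular alkylation, or capture of the alkoxyphosphonium ion by the reduced azodicarboxylate, may outrun the slow 20-membered ring closure. Fallback, setting out from 12 and closing the same N–CH2 bond through a reversible imine:
- One-pot borylation/Suzuki coupling of 12 with 19 (conditions of step 11, one extra equivalent of base) passes through the boronate acid F4 and gives the hydroxybutyl enamide acid F5.
- EDC/HOBt coupling with 3-azidopropan-1-amine gives the azido amide alcohol F6.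
- Oxidation with the periodinane 1,1,1-triacetoxy-1,1-dihydro-1,2-benziodoxol-3(1H)-one (CH2Cl2, NaHCO3) gives the azido aldehyde F7.
- PPh3 in toluene at high dilution gives the iminophosphorane F8 (Staudinger reaction), which closes the ring by intramolecular aza-Wittig reaction to the macrocyclic imine F9.
- NaBH(OAc)3/AcOH reduces the C=N bond and gives 23 directly, so the sulfonamide and its removal are not needed.

Step 6. Addition of the phosphonate anion to the neopentyl-type aldehyde may be slow, and Z-selectivity may erode. Fallback, setting out from 6: lithiated trimethylsilyldiazomethane (LDA, THF, −78 °C → rt, Colvin rearrangement) converts the aldehyde into the terminal alkyne F10. LDA and then Boc2O give the tert-butyl alkynoate F11. Semi-hydrogenation over Pd/CaCO3 poisoned with Pb(OAc)2 (quinoline, H2) gives the Z-enoate and returns to the route at 10.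

Further compounds
F1 | step 4 | racemic endo cycloadduct (6 and its enantiomer, 1:1) | CC(C)(C)[Si](C)(C)OC=1CC[C@](C=O)(c2cc(Br)ccc2OCOC)[C@@H](N(C)C)C=1.CC(C)(C)[Si](C)(C)OC=1CC[C@@](C=O)(c2cc(Br)ccc2OCOC)[C@H](N(C)C)C=1
F2 | step 4 | racemic Z-enoate (10 and its enantiomer, 1:1) | CC(C)(C)[Si](C)(C)OC=1CC[C@](/C=C\C(=O)OC(C)(C)C)(c2cc(Br)ccc2OCOC)[C@@H](N(C)C)C=1.CC(C)(C)[Si](C)(C)OC=1CC[C@@](/C=C\C(=O)OC(C)(C)C)(c2cc(Br)ccc2OCOC)[C@H](N(C)C)C=1
F3 | step 4 | (1R,2R) enantiomer of 10 | CC(C)(C)[Si](C)(C)OC=1CC[C@@](/C=C\C(=O)OC(C)(C)C)(c2cc(Br)ccc2OCOC)[C@H](N(C)C)C=1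
F4 | step 12 | (2Z)-3-[(4aR,9bS)-3-oxo-8-(4,4,5,5-tetramethyl-1,3,2-dioxaborolan-2-yl)-1,2,3,4-tetrahydrodibenzo[b,d]furan-9b(4aH)-yl]prop-2-enoic acid (not isolated) | O=C1CC[C@]2(/C=C\C(=O)O)c3cc(B4OC(C)(C)C(C)(C)O4)ccc3O[C@@H]2C1
F5 | step 12 | (2Z)-3-[(4aR,9bS)-8-[(1Z)-3-[(4-hydroxybutyl)amino]-3-oxoprop-1-en-1-yl]-3-oxo-1,2,3,4-tetrahydrodibenzo[b,d]furan-9b(4aH)-yl]prop-2-enoic acid | O=C1CC[C@]2(/C=C\C(=O)O)c3cc(/C=C\C(=O)NCCCCO)ccc3O[C@@H]2C1
F6 | step 12 | N-(3-azidopropyl) amide of F5 | O=C1CC[C@]2(/C=C\C(=O)NCCCN=[N+]=[N-])c3cc(/C=C\C(=O)NCCCCO)ccc3O[C@@H]2C1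
F7 | step 12 | azido aldehyde (4-oxobutyl amide) from F6 | O=C1CC[C@]2(/C=C\C(=O)NCCCN=[N+]=[N-])c3cc(/C=C\C(=O)NCCCC=O)ccc3O[C@@H]2C1
F8 | step 12 | iminophosphorane from F7 (not isolated) | O=C1CC[C@]2(/C=C\C(=O)NCCCN=P(c4ccccc4)(c4ccccc4)c4ccccc4)c3cc(/C=C\C(=O)NCCCC=O)ccc3O[C@@H]2C1
F9 | step 12 | 20-membered cyclic imine, C=N in place of the N–CH2 bond of 23 (not isolated) | O=C1CC[C@]23/C=C\C(=O)NCCCN=CCCCNC(=O)/C=C\c4ccc(c2c4)O[C@@H]3C1
F10 | step 6 | (3S,4S)-4-[5-bromo-2-(methoxymethoxy)phenyl]-1-[(tert-butyldimethylsilyl)oxy]-4-ethynyl-N,N-dimethylcyclohex-1-en-3-amine | CC(C)(C)[Si](C)(C)OC=1CC[C@](C#C)(c2cc(Br)ccc2OCOC)[C@@H](N(C)C)C=1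
F11 | step 6 | tert-butyl 3-{(1S,2S)-1-[5-bromo-2-(methoxymethoxy)phenyl]-4-[(tert-butyldimethylsilyl)oxy]-2-(dimethylamino)cyclohex-3-en-1-yl}prop-2-ynoate | CC(C)(C)[Si](C)(C)OC=1CC[C@](C#CC(=O)OC(C)(C)C)(c2cc(Br)ccc2OCOC)[C@@H](N(C)C)C=1
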